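**Retrosynthetic overview** (oxolane locants used throughout: O1, C2 = aryl carbon, C3 = CH2OH carbon, C4 = aroyl carbon, C5 = ring CH2)
- Last disconnection: the C4 aryl ketone and the C3 hydroxymethyl group are released together by adding 3,4,5-trimethoxyphenyllithium to a cis-fused γ-lactone (C4–C(=O)–O–CH2–C3).
- Key disconnection: the bicyclic lactone is cut at C2–C3 and O1–C5 into veratraldehyde and 3-(bromomethyl)furan-2(5H)-one. Forward, an asymmetric chromium-catalysed allylation makes C2–C3, and the resulting alkoxide closes O1–C5 by oxa-Michael addition in the same flask.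
- Enabling feature: the cis C3–CH2OH / C4–C(=O) pair is a latent five-membered lactone. As a butenolide it makes C5 an allylic CH2Br and C3 the γ-carbon of a 2-carbonyl allyl metal of locked alkene geometry; after allyl transposition C4=C5 is a Michael acceptor. The cis ring fusion then fixes C3/C4.
- Ring order: lactone ring (present from the start) → oxolane ring (key step) → lactone ring opened (last step).

Key step: step 2

Assumption: the (S,S)-ligand in step 2 is taken to deliver the (S)-carbinol; if the sense proves opposite, its mirror image is used.

Step 1
Reactants: 1 3-methylidenedihydrofuran-2(3H)-one (α-methylene-γ-butyrolactone)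
Product: 3 3-(bromomethyl)furan-2(5H)-one, via dibromolactone 2 (not isolated)
Conditions: Br2 (1.0 equiv), CH2Cl2, 0 °C; then Et3N (1.1 equiv), 0 °C to rt
Reagents that add atoms: bromine BrBr
Why: Electrophilic bromine addition to the exocyclic alkene followed by amine-induced E2 dehydrobromination (tertiary α-bromide, anti ring C–H) should give the conjugated endocyclic butenolide carrying the primary allylic bromide, with no stereocentre remaining (bromination–dehydrobromination).

Step 2
Reactants: 3 3-(bromomethyl)furan-2(5H)-one; 4 3,4-dimethoxybenzaldehyde (veratraldehyde)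
Product: 6 (1R,5R,6S)-6-(3,4-dimethoxyphenyl)-3,7-dioxabicyclo[3.3.0]octan-2-one, via silyl ether 5 (not isolated)
Conditions: CrCl2 (10 mol%), (S,S)-1,8-bis(4-isopropyl-4,5-dihydrooxazol-2-yl)-3,6-diphenyl-9H-carbazole (12 mol%), Mn powder (2 equiv), Me3SiCl (1.5 equiv), i-Pr2NEt (0.3 equiv), THF, 0 °C to rt; then Bu4NF (4 equiv), THF (0.02 M), 0 °C to rt
Reagents that add atoms: none
Why: Proposed new method: Mn-regenerated divalent chromium turns bromide 3 into a trivalent allylchromium species that adds to 4 through its γ-carbon in a closed six-membered chair transition state (closest known type: ligand-controlled catalytic asymmetric Nozaki–Hiyama–Kishi allylation with 2-carbonyl-substituted allyl bromides), forming the C2–C3 bond and silyl ether 5. Because the butenolide ring holds the ring CH2O carbon trans to the CH2Cr terminus, the reagent behaves like an (E)-crotyl metal and should give the anti adduct, so C3 is set relative to C2 by the chair while the absolute sense at C2 is set by the bis(oxazoline) ligand. Fluoride then frees the alkoxide, which adds to the exocyclic methylidene carbon (O1–C5 bond) in a 5-endo-trig oxa-Michael closure of the oxolane; this mode is stereoelectronically disfavoured but documented for hydroxyl-derived alkoxides adding to vinyl sulfones and enones, which is the closest known type, and it has not been shown for an α-methylidene lactone. The enolate should be protonated on the face that gives the cis-fused 5/5 bicycle, the only low-strain fusion, which sets C4. The step needs conjugate O-attack to beat acyl transfer to the lactone carbonyl and intermolecular addition: acyl transfer must pass through a strained 7-methylidene-2,6-dioxabicyclo[2.2.1]heptane tetrahedral intermediate and is reversible, the cyclic ether is the thermodynamic sink, and high dilution suppresses oligomers.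

Step 3
Reactants: 6 (1R,5R,6S)-6-(3,4-dimethoxyphenyl)-3,7-dioxabicyclo[3.3.0]octan-2-one; 7 5-bromo-1,2,3-trimethoxybenzene
Product: 10 (2S,3R,4R)-2-(3,4-dimethoxyphenyl)-3-(hydroxymethyl)-4-(3,4,5-trimethoxybenzoyl)oxolane, via aryllithium 8 (not isolated), via lithium hemiketalate 9 (not isolated)
Conditions: 7 (1.2 equiv), n-BuLi (1.15 equiv), THF, −78 °C; then 6 in THF, −78 °C; AcOH (2 equiv), −78 °C to rt
Reagents that add atoms: none
Why: Bromine–lithium exchange gives the aryllithium, whose 1,2-addition to the lactone carbonyl from the convex face should stop at the lithium hemiketal alkoxide at −78 °C, and protonation opens it to the aryl ketone and the free hydroxymethyl group without touching C2, C3 or C4, whose cis C3/C4 relationship is inherited from the ring fusion (acyl substitution of a lactone by an organolithium).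

**Compound list**
1 | 3-methylidenedihydrofuran-2(3H)-one | C=C1CCOC1=O | starting material
2 | 3-bromo-3-(bromomethyl)dihydrofuran-2(3H)-one (racemic) | BrCC1(Br)CCOC1=O | intermediate
3 | 3-(bromomethyl)furan-2(5H)-one | BrCC1=CCOC1=O | intermediate
4 | 3,4-dimethoxybenzaldehyde | COc1ccc(C=O)cc1OC | starting material
5 | (4R)-4-[(S)-(3,4-dimethoxyphenyl)(trimethylsilyloxy)methyl]-3-methylidenedihydrofuran-2(3H)-one | COc1ccc([C@@H](O[Si](C)(C)C)[C@H]2COC(=O)C2=C)cc1OC | intermediate
6 | (1R,5R,6S)-6-(3,4-dimethoxyphenyl)-3,7-dioxabicyclo[3.3.0]octan-2-one (cis-fused, aryl exo) | COc1ccc([C@H]2OC[C@@H]3C(=O)OC[C@H]23)cc1OC | intermediate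
7 | 5-bromo-1,2,3-trimethoxybenzene | COc1cc(Br)cc(OC)c1OC | starting material
8 | (3,4,5-trimethoxyphenyl)lithium | [Li]c1cc(OC)c(OC)c(OC)c1 | intermediate
9 | lithium alkoxide of the cis-fused bicyclic hemiketal from 6 and 8 (new aryl group exo) | COc1ccc([C@H]2OC[C@@H]3[C@@]([O-])(c4cc(OC)c(OC)c(OC)c4)OC[C@H]23)cc1OC.[Li+] | intermediate
10 | (2S,3R,4R)-2-(3,4-dimethoxyphenyl)-3-(hydroxymethyl)-4-(3,4,5-trimethoxybenzoyl)oxolane | COc1ccc([C@H]2OC[C@H](C(=O)c3cc(OC)c(OC)c(OC)c3)[C@@H]2CO)cc1OC | target

**Step count and risks**
Total step count: 3. Longest linear sequence: 3 steps (1 → 3 → 6 → 10).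

Steps most likely to fail:

1. Step 2 (proposed method). The ring closure may stall after the allylation, or the freed alkoxide may transfer the lactone acyl group or shift the methylidene double bond into the ring instead of adding 5-endo. Loss of facial control in the allylation is a smaller risk.

2. Step 3. The aryllithium may enolise the lactone, which can be followed by β-elimination of the ring alkoxide. Double addition and epimerisation at C4 of the ketone during work-up or chromatography are further risks. Fallback for step 3, setting out from 6 and returning at 10: i-Bu2AlH in toluene at −78 °C should reduce 6 to (1R,5R,6S)-6-(3,4-dimethoxyphenyl)-3,7-dioxabicyclo[3.3.0]octan-2-ol F1 as an anomeric mixture of the cis-fused lactol. The Grignard reagent (3,4,5-trimethoxyphenyl)magnesium bromide F2 is made from 7 and Mg in THF; used at 2.5 equiv, it should add to the open hydroxy aldehyde form of F1 to give (2S,3R,4R)-2-(3,4-dimethoxyphenyl)-3-(hydroxymethyl)-4-[hydroxy(3,4,5-trimethoxyphenyl)methyl]oxolane F3 as a mixture of carbinol epimers. MnO2 in CH2Cl2 should oxidise only the benzylic secondary alcohol of F3 under neutral conditions, giving 10.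

3. Step 1. Dehydrobromination may run towards the exocyclic bromomethylidene lactone, or the amine may quaternise the allylic bromide. Fallback for step 1, setting out from 1 and returning at 3: radical allylic bromination of 1 (N-bromosuccinimide, catalytic (PhCO2)2, PhCF3, reflux; Wohl–Ziegler) should abstract the ring allylic hydrogen and deliver bromine at the exocyclic terminus of the allyl radical, giving the conjugated butenolide 3 directly. No new compound arises on this way, so its entry below is F0.

**Further compounds**
F1 | step 3 | (1R,5R,6S)-6-(3,4-dimethoxyphenyl)-3,7-dioxabicyclo[3.3.0]octan-2-ol | COc1ccc([C@H]2OC[C@@H]3C(O)OC[C@H]23)cc1OC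
F2 | step 3 | (3,4,5-trimethoxyphenyl)magnesium bromide | Br[Mg]c1cc(OC)c(OC)c(OC)c1
F3 | step 3 | (2S,3R,4R)-2-(3,4-dimethoxyphenyl)-3-(hydroxymethyl)-4-[hydroxy(3,4,5-trimethoxyphenyl)methyl]oxolane | COc1ccc([C@H]2OC[C@H](C(O)c3cc(OC)c(OC)c(OC)c3)[C@@H]2CO)cc1OC
F0 | step 1 | none | none
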